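| flask | free monomer | protic impurity | initiator | remark | time |
|---|---|---|---|---|---|
| delta | 16 mM | 0.80 mM | 0.34 mol% | run made earlier |  |
| epsilon | 16 mM | 0.80 mM | 0.75 mol% | run made earlier |  |
| eta | 32 mM | 0.80 mM | 0.5 mol% | run made earlier |  |
| Friday's | 16 mM | 0.800 mM | 0.5 mol% |  | 40 min |
| Monday's | 16 mM | 0.800 mM | 0.5 mol% |  | 80 min |

- delta (time / min: free monomer / %, monomer in chains / %): 2.00: 95.5, 0.8; 3.00: 93.8, 3.4; 4.00: 91.7, 4.3; 6.00: 87.9, 9.5; 10.0: 80.0, 18.3; 15.0: 66.3, 27.4; 25.0: 48.4, 47.8
- epsilon (time / min: free monomer / %, monomer in chains / %): 2.00: 96.3, 2.6; 3.00: 90.6, 5.9; 4.00: 88.5, 11.1; 6.00: 77.9, 16.5; 10.0: 61.2, 33.0; 15.0: 45.2, 49.0; 25.0: 25.2, 71.0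
- eta (time / min: free monomer / %, monomer in chains / %): 5.00: 73.2, 27.0; 10.0: 46.4, 53.8; 15.0: 28.4, 70.4; 20.0: 17.6, 80.4; 25.0: 12.0, 85.9

(scatter of a reading: 1 percentage point)

- on the list of suspects stand: free monomer + living end -> monomer in chains + living end; protic impurity + free monomer -> quenched substrate; monomer in chains + living end -> free monomer + living end; free monomer + initiator -> living end + monomer in chains

- which of these there is most of at the end, counted by the free monomer in it, Friday's (monomer in chains / free monomer)
- which of these there is most of at the end, counted by the free monomer in it, Monday's (monomer in chains / free monomer)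
- how much there is at the end of the one of these that leads, in percent of the free monomer charged: Friday's
- how much there is at the end of the one of these that leads, in percent of the free monomer charged: Monday's

The constants of this flask were hidden, so I read two of them from the eta tail. Free monomer fell from 46.4% to 28.4% between 10.0 min and 15.0 min, and from 17.6% to 12.0% between 20.0 min and 25.0 min. A straight line of rate against fraction left then has a pseudo-first-order slope of 0.110 min⁻¹, and it reaches zero rate at a fraction 4.59% of the eta charge. I called that concentration, 1.47 mM, the floor: the free monomer level at which propagation and depropagation balance, the equilibrium monomer concentration. Both values are reckoned from those eta readings, each with a scatter of 1 percentage point, so both are rough estimates.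

Friday's and Monday's flasks have the same loading on half the free monomer. I took living ends as proportional to initiator, so I halved the slope to 0.0549 min⁻¹. Then I added the processes one at a time.

| Chains, fraction of charge | Friday's, 40 min | Monday's, 80 min |
|---|---|---|
| Propagation | 88.9% | 98.8% |
| Plus quench | 84.4% | 93.8% |
| Plus depropagation | 76.3% | 84.7% |

The quench takes a fraction 5.00%, near the 3.80% missing from the last epsilon reading. The floor holds back a fraction 9.19%, so chains approach a ceiling of 85.8%. Initiation, the remaining process, brings a lag: the delta run had 0.8% in chains after 2.00 min. My clock started at zero, so my figures run slightly ahead.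

The forecast put monomer in chains in the lead in both flasks, at 74.5% on Friday's and 90% on Monday's, "allowing for slight reversibility".

The simulation gave monomer in chains in the lead in both: 74.5% against 20.5% free monomer on Friday's, and 84.8% against 10.2% on Monday's.

    free monomer + living end → monomer in chains + living end, rate k1*[living end]*[free monomer] (k = 750 L mol⁻¹ min⁻¹)
    protic impurity + free monomer → quenched substrate (k = 20.0 L mol⁻¹ min⁻¹)
    monomer in chains + living end → free monomer + living end, rate k3*[living end] as long as [monomer in chains] is above zero (k = 1.10 min⁻¹)
    free monomer + initiator → living end + monomer in chains (k = 12.0 L mol⁻¹ min⁻¹)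

In Friday's flask, chains were made 5.93 times faster than used up at 16.1 min, but 2.24 times faster at 40.0 min. Free monomer over my floor gives 2.23 at that end, and 1.11 on Monday's. In the neighbour charged with 4.0 mM, with the same protic impurity, the floor is a fraction 36.8% of the charge, so the ceiling is 43.3% and my reckoning gives 18.3% in chains. The simulation gave 13.1% in chains, with 68.4% still free.

The numbers in the tables were computed with constants of no real substance; the scatter is artificial.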